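## The problem

Conneotricone (27) is a depsidone. Ring A and ring B are joined twice, by a diaryl ether (A5–O–B6) and by an aryl ester (A6–C(=O)–O–B1), which together close a seven-membered dioxepinone. Ring B also carries a γ-lactone (phthalide) across B4 (carbonyl) and B5 (CH2). Ring A is pentasubstituted (A1 CH3, A2 H, A3 OH, A4 CO2H, A5 O-aryl, A6 C=O) and ring B is hexasubstituted (B1 O-acyl, B2 CH2OH, B3 OH, B4 C=O, B5 CH2O, B6 O-aryl).

There is no stereocentre, so the task is entirely regiochemical. Eleven substituents must be placed, and like functions must be told apart: the two carboxyl carbons at A4 and A6 (both ortho to the ether, either could lactonise), the three oxygens of ring B, and the two benzylic C–O groups. The ether oxygen has four ortho substituents, which makes intermolecular copper- or palladium-mediated aryl ether coupling unattractive.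

Three groups limit the late chemistry. The depsidone ester is opened by alkoxide, hydroxide or hydride, so nothing basic may follow ring closure. The B2 hydroxymethyl group lies between two ring oxygens and ionises towards an ortho-quinone methide under protic or Lewis acid. The A4 acid is a 2,6-dioxygenated benzoic acid and decarboxylates in hot acid.

The feature that opens the problem is the contiguous pattern on ring A: methyl (A1), hydrogen (A2), oxygen (A3), carboxyl (A4), aryloxy (A5), carboxyl (A6). A 4-aryloxy-6-methyl-2-pyrone-3,5-dicarboxylate gives exactly this pattern when its O–C(=O) unit is replaced by the two carbons of a ketene acetal. The hindered ether can therefore be made by addition–elimination on the pyrone before ring A exists.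

## Retrosynthesis

**27 ⇒ 26 ⇒ 25 (unmasking, no skeletal bond cut).** The B2 alcohol is kept as a tert-butyldiphenylsilyl ether to the end (26) and freed with buffered fluoride. An ester at this position would need base or hydride for removal, which the depsidone ester does not tolerate. Before that, BCl3 converts 25 into 26 by cleaving the A3 and B3 methyl ethers, each ortho to a carbonyl, and the A4 tert-butyl ester. The order matters: the Lewis acid is used while the benzylic oxygen is still shielded by the bulky silyl group. The forward steps must spare the diaryl ether, the aryl ester and the phthalide.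

**25 ⇒ 24 ⇒ 23 (cut A6–C(=O)–O–B1).** The seven-membered ring is opened at the ester, not at the ether: lactonisation of a 2-(2-hydroxyaryloxy)benzoic acid is classical, whereas closing the ether last would again need a tetra-ortho-substituted C–O coupling. Only the A6 acid and the B1 phenol may be free. In 23 they are the only benzyl-protected functions (benzyl ester and benzyl ether), so one neutral hydrogenolysis gives 24. The A4 carboxyl is a tert-butyl ester, which cannot transacylate to the B1 phenol, so the wrong depsidone cannot form.

**23 ⇒ 19 + 20 (cut A1–A2 and A3–A4; key step).** Ring A is removed entirely. The alternative, a preformed hexasubstituted ring A joined to ring B by aryl ether coupling, meets the hindrance described above. The precursor 19 is a 2-pyrone whose substituents come from a malonate and an acetoacetate, and 20 is 1,1-dimethoxyethene. The forward reaction must place the methoxy group at A3, beside the A4 ester, and must not expel the aryloxide from C4.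

**19 ⇒ 12 + 18 (cut pyrone C4–O).** C4 of the pyrone is the β-carbon of both the lactone carbonyl and the C3 ester, so a sulfonyl group there is displaced by a phenoxide by addition–elimination. This replaces a hindered arene coupling by a vinylogous acyl substitution. The forward step needs one free phenol (B6–OH of 12) and attack at C4 in preference to C6 or C2.

**18 ⇒ 17 ⇒ 14 + 15; 14 ⇒ 13.** Sulfone 18 comes from sulfide 17 by oxidation. Pyrone 17 is cut at C4–C5 and O1–C2 into the ketene dithioacetal 14 (from tert-butyl methyl malonate 13, CS2 and MeI) and benzyl acetoacetate 15. This route delivers the two esters already differentiated (tert-butyl at C3, benzyl at C5) and the C4 leaving group in the same step. Acylation routes to a 4-hydroxypyrone give no C3 ester.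

**12 ⇒ 10 ⇒ 9 ⇒ 8 ⇒ 7 ⇒ 6 ⇒ 5 ⇒ 4 ⇒ 2 ⇒ 1.** The ring B phenol is traced to methyl orsellinate (1), which supplies B1–O, B3–O, the B4 carboxyl and the B5 carbon.
- B6–OH comes from the C–Br bond of 10 by borylation and oxidation, so it appears last and alone; a catechol never has to be differentiated.
- The silyl ether, the alcohol 9 and the aldehyde 8 trace the B2 carbon back to a formyl group.
- The methyl and benzyl ethers (8, 7) come from the two hydroxyls of 6, distinguished by their hydrogen bonding.
- The formyl group of 6 enters at the only free position of 5.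
- The bromine of 5 enters para to the chelated hydroxyl of 5,7-dihydroxyphthalide (4). It serves twice, as blocking group for the formylation and as precursor of the B6 oxygen.
- 4 comes from 1 by benzylic bromination of the diacetate 2 and lactonisation.

## Roads not taken

**Alternative 1:** ring B by cycloaddition of a siloxyfuran with an ynoate. The cut is B3–B4 and B5–B6. A 2-silyloxy-4-benzyloxy-3-(methoxymethoxymethyl)furan A2 would add to methyl 4-silyloxybut-2-ynoate A3, and the oxa-bridged adduct would open to the hexasubstituted benzoate A1 with B6–OH free and B3 silylated.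
- Merit: one step sets all six substituents of ring B and differentiates the hydroquinone oxygens. In step economy for ring B this is clearly better than the nine linear steps (1–9) spent here on phenol 12.
- Weak points: A2 needs its own multistep synthesis. Silyloxyfurans tend to give vinylogous Michael adducts with ynoates in place of cycloadducts. The direction of bridge opening must be controlled.
- Comparison: A1 leaves ring A and the tetra-ortho ether untouched, which are the harder part of the target. Against the shorter ring B synthesis, the chosen plan sets regiochemistry that is predictable at every step from a cheap arene, and a key step that deals with ring A and the ether together. A1 could in principle replace 12 in the chosen route after protecting-group adjustment, so the two ideas are complementary.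

**Alternative 2:** late carbonylative closure of the phthalide. The cut is B4–C(=O) and C(=O)–O. The bromo diol depsidone A5 would be carbonylated (Pd(OAc)2, bisphosphine, CO), and the B5 hydroxymethyl group would trap the acyl palladium to give A4, the target as its A3 methyl ether and A4 methyl ester.
- Merit: the lactone carbonyl arrives catalytically at the end, and ring B needs no carboxyl during its assembly.
- Weak points: oxidative addition must occur at a bromide flanked by a free phenol and a hydroxymethyl group on an electron-rich ring. Amine base, CO and heat act on an alkoxide-sensitive depsidone. A4 still carries a methyl ester and a methyl ether, whose removal needs nucleophilic or strongly Lewis acidic conditions in the presence of the free B2 hydroxymethyl group.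
- Comparison: A5 requires the same hindered ether and a ring B of the same length as 12, so nothing is saved. The chosen plan carries the phthalide from step 2 at no cost and keeps its final steps non-basic.

**Alternative 3:** Baeyer–Villiger ring expansion of a xanthone. The cut is the B1–O ester bond. The xanthone A7 would be treated with CF3CO3H, and migration of B1 to oxygen would give the depsidone A6 (A3 triflate, A4 methyl ester, B2 acetoxymethyl, B3 methyl ether).
- Merit: the xanthone ether ring closes intramolecularly, so the hindered ether is made at least as easily as by the addition–elimination used here, and no lactonisation is needed.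
- Weak points: a xanthone carbonyl is doubly conjugated and a poor Baeyer–Villiger substrate. The migrating carbon B1 is para to the phthalide carbonyl, so the triflate on ring A is the only bias for the regiochemistry. A strong peracid meets a benzylic acetate. A6 then needs triflate, acetate, methyl ester and methyl ether removed from a base-sensitive depsidone.
- Comparison: the chosen plan sets against the easy ether closure an ester regiochemistry that cannot go wrong (only the A6 acid is free in 24) and a protecting-group set removed by hydrogenolysis, BCl3 and fluoride only.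

Key step: step 14

**Remarks on the chemistry.**
- Phthalide numbering is used in names: C1 carbonyl, O2, C3 methylene, C4–C7 benzo carbons. C7 corresponds to B3, C6 to B2, C5 to B1 and C4 to B6.
- "Ar" is the 5-benzyloxy-6-[(tert-butyldiphenylsilyloxy)methyl]-7-methoxyphthalid-4-yl group of 12.
- Assumption: methyl orsellinate (1), tert-butyl methyl malonate (13), benzyl acetoacetate (15) and 1,1-dimethoxyethene (20, freshly distilled) are purchased.
- Intermediate 21 is racemic and transient; the target has no stereocentre.

## Route

Step 1
Reactants: 1 methyl orsellinate (methyl 2,4-dihydroxy-6-methylbenzoate)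
Product: 2 methyl 2,4-diacetoxy-6-methylbenzoate
Conditions: Ac2O, pyridine, DMAP (cat.), CH2Cl2, rt
Reagents that add atoms: acetic anhydride, CC(=O)OC(C)=O
Why: DMAP-catalysed O-acetylation of both phenols; the acetates deactivate the ring so that the next bromination is benzylic and not nuclear.

Step 2
Reactants: 2 methyl 2,4-diacetoxy-6-methylbenzoate
Product: 4 5,7-dihydroxyphthalide, via benzylic bromide 3 (not isolated)
Conditions: NBS, AIBN (cat.), PhCF3, 85 °C; concentrate; 3 M HCl–1,4-dioxane, 90 °C
Reagents that add atoms: N-bromosuccinimide, O=C1CCC(=O)N1Br (bromine of 3); water, O (one lactone oxygen of 4)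
Why: Wohl–Ziegler bromination of the only benzylic methyl group, then acid hydrolysis, in which the acetates are cleaved and the bromomethyl group lactonises onto the neighbouring methyl ester (five-membered ring).

Step 3
Reactants: 4 5,7-dihydroxyphthalide
Product: 5 4-bromo-5,7-dihydroxyphthalide
Conditions: NBS (1.0 equiv), MeCN, −20 → 0 °C
Reagents that add atoms: N-bromosuccinimide, O=C1CCC(=O)N1Br
Why: Electrophilic bromination of a 2,4-dihydroxybenzoyl system goes para to the chelated hydroxyl (C4) in preference to the position between the hydroxyls; the bromine blocks C4 for step 4 and is the later source of the B6 oxygen.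

Step 4
Reactants: 5 4-bromo-5,7-dihydroxyphthalide
Product: 6 4-bromo-6-formyl-5,7-dihydroxyphthalide
Conditions: Cl2CHOMe, TiCl4, CH2Cl2, 0 °C → rt; then 1 M HCl
Reagents that add atoms: dichloromethyl methyl ether, COC(Cl)Cl (formyl carbon); water, O (formyl oxygen)
Why: Rieche formylation; the titanium phenoxide directs the electrophile ortho to oxygen, and C6, ortho to both hydroxyls, is the only free ring position.

Step 5
Reactants: 6 4-bromo-6-formyl-5,7-dihydroxyphthalide
Product: 7 5-benzyloxy-4-bromo-6-formyl-7-hydroxyphthalide
Conditions: BnBr (1.05 equiv), K2CO3 (1.1 equiv), DMF, rt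
Reagents that add atoms: benzyl bromide, BrCc1ccccc1
Why: Williamson etherification with one equivalent of base; the C5 hydroxyl (para to the lactone carbonyl, one hydrogen bond) should react before the C7 hydroxyl, which is held between two carbonyl groups.

Step 6
Reactants: 7 5-benzyloxy-4-bromo-6-formyl-7-hydroxyphthalide
Product: 8 5-benzyloxy-4-bromo-6-formyl-7-methoxyphthalide
Conditions: MeI (3 equiv), K2CO3, DMF, 40 °C
Reagents that add atoms: iodomethane, CI
Why: Williamson methylation of the remaining chelated phenol with excess MeI; no other acidic site is present.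

Step 7
Reactants: 8 5-benzyloxy-4-bromo-6-formyl-7-methoxyphthalide
Product: 9 5-benzyloxy-4-bromo-6-(hydroxymethyl)-7-methoxyphthalide
Conditions: NaBH4, THF–MeOH, 0 °C
Reagents that add atoms: none
Why: Borohydride reduction of the aryl aldehyde; the phthalide lactone and the aryl bromide are inert at 0 °C.

Step 8
Reactants: 9 5-benzyloxy-4-bromo-6-(hydroxymethyl)-7-methoxyphthalide
Product: 10 5-benzyloxy-4-bromo-6-[(tert-butyldiphenylsilyloxy)methyl]-7-methoxyphthalide
Conditions: TBDPSCl, imidazole, DMF, rt
Reagents that add atoms: tert-butyl(chloro)diphenylsilane, CC(C)(C)[Si](Cl)(c1ccccc1)c1ccccc1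
Why: Silylation of the primary benzylic alcohol; the bulky silyl group withstands base, heat, hydrogenolysis and carbodiimide, and its oxygen is shielded from Lewis acid.

Step 9
Reactants: 10 5-benzyloxy-4-bromo-6-[(tert-butyldiphenylsilyloxy)methyl]-7-methoxyphthalide
Product: 12 5-benzyloxy-6-[(tert-butyldiphenylsilyloxy)methyl]-4-hydroxy-7-methoxyphthalide, via aryl boronate 11 (not isolated)
Conditions: B2pin2, PdCl2(dppf) (5 mol %), KOAc, 1,4-dioxane, 90 °C; then 30% H2O2, aq. NaHCO3, THF, 0 °C → rt
Reagents that add atoms: bis(pinacolato)diboron, CC1(C)OB(OC1(C)C)B1OC(C)(C)C(C)(C)O1 (boryl group of 11); hydrogen peroxide, OO (phenol oxygen of 12)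
Why: Miyaura borylation of the aryl bromide, then peroxide oxidation of the C–B bond (aryl shift from boron to oxygen) gives the B6 phenol as the only free hydroxyl; acetate and bicarbonate spare the lactone and the silyl ether.

Step 10
Reactants: 13 tert-butyl methyl malonate
Product: 14 1-tert-butyl 3-methyl 2-[bis(methylsulfanyl)methylidene]propanedioate
Conditions: CS2, K2CO3, DMF, 0 °C; then MeI, rt
Reagents that add atoms: carbon disulfide, S=C=S; iodomethane, CI
Why: Standard ketene dithioacetal synthesis: the malonate carbanion adds to CS2 and the dithiolate is S-methylated twice.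

Step 11
Reactants: 14 1-tert-butyl 3-methyl 2-[bis(methylsulfanyl)methylidene]propanedioate; 15 benzyl acetoacetate
Product: 17 5-benzyl 3-tert-butyl 6-methyl-4-(methylsulfanyl)-2-oxo-2H-pyran-3,5-dicarboxylate, via acyclic substitution adduct 16 (not isolated)
Conditions: K2CO3, DMSO, rt → 50 °C
Reagents that add atoms: none
Why: Vinylic substitution (addition–elimination) of one methylsulfanyl group by the acetoacetate carbanion, then lactonisation of the enol oxygen onto the methyl ester (the tert-butyl ester is too hindered and the push–pull double bond isomerises freely); this is the ketene dithioacetal synthesis of 4-methylsulfanyl-2-pyranones.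

Step 12
Reactants: 17 5-benzyl 3-tert-butyl 6-methyl-4-(methylsulfanyl)-2-oxo-2H-pyran-3,5-dicarboxylate
Product: 18 5-benzyl 3-tert-butyl 4-(methanesulfonyl)-6-methyl-2-oxo-2H-pyran-3,5-dicarboxylate
Conditions: mCPBA (2.5 equiv), CH2Cl2, 0 °C → rt; used without chromatography
Reagents that add atoms: 3-chloroperbenzoic acid, OOC(=O)c1cccc(Cl)c1
Why: Peracid oxidation of the sulfide to the sulfone turns the C4 substituent into a good leaving group; the electron-poor ring double bonds are not epoxidised.

Step 13
Reactants: 12 5-benzyloxy-6-[(tert-butyldiphenylsilyloxy)methyl]-4-hydroxy-7-methoxyphthalide; 18 5-benzyl 3-tert-butyl 4-(methanesulfonyl)-6-methyl-2-oxo-2H-pyran-3,5-dicarboxylate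
Product: 19 5-benzyl 3-tert-butyl 4-(ArO)-6-methyl-2-oxo-2H-pyran-3,5-dicarboxylate (Ar as defined in the remarks)
Conditions: Cs2CO3 (1.2 equiv), MeCN, 0 °C → rt
Reagents that add atoms: none
Why: Nucleophilic vinylic substitution (addition–elimination) at C4, the β-carbon of the lactone carbonyl and of the C3 ester, with methanesulfinate as leaving group; 4-halo- and 4-sulfonyloxy-2-pyranones and coumarins react in the same way with phenoxides.

Step 14
Reactants: 19 5-benzyl 3-tert-butyl 4-(ArO)-6-methyl-2-oxo-2H-pyran-3,5-dicarboxylate; 20 1,1-dimethoxyethene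
Product: 23 1-benzyl 3-tert-butyl 2-(ArO)-4-methoxy-6-methylbenzene-1,3-dicarboxylate, via bridged lactone cycloadduct 21 (not isolated), via dimethoxycyclohexadiene 22 (not isolated)
Conditions: 20 (8 equiv), toluene, 110 °C, sealed base-washed tube
Reagents that add atoms: none
Why: Inverse-electron-demand Diels–Alder reaction in which the pyrone, made electron-poor by the C3 and C5 esters and the lactone carbonyl, is the diene (C3=C4–C5=C6) and the ketene acetal 20 is the electron-rich dienophile. Bond formation should be asynchronous: the nucleophilic CH2 of 20 attacks C6 (δ-terminus of the dienyl lactone and β-carbon of the C5 ester) and the acetal carbon closes onto C3 to give the bridged lactone 21; this polarity match, reinforced by both esters, places the methoxy group at A3 beside the A4 ester and is the only regiochemistry the step needs. Cycloreversion of 21 expels CO2 to give diene 22, and 1,2-elimination of methanol across A2–A3 aromatises the ring to 23. Ring A is therefore closed by an intermolecular [4+2] cycloaddition that makes the A1–A2 and A3–A4 bonds, followed by two eliminations, with the diaryl ether already in place. The two bridgehead stereocentres of 21 vanish on aromatisation, so no stereocontrol is required. The closest known reaction type is the cycloaddition of 3-alkoxycarbonyl-2-pyrones with 1,1-dialkoxyethenes, which gives ortho-alkoxybenzoates with loss of CO2 and alcohol. The required chemoselectivity, addition across C3/C6 in preference to displacement of the aryloxide at C4, is expected because the aryloxide is a poorer leaving group than the sulfinate of step 13 and the conditions are neutral, which also spares the silyl ether, both esters and the phthalide.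

Step 15
Reactants: 23 1-benzyl 3-tert-butyl 2-(ArO)-4-methoxy-6-methylbenzene-1,3-dicarboxylate
Product: 24 3-(tert-butoxycarbonyl)-2-{6-[(tert-butyldiphenylsilyloxy)methyl]-5-hydroxy-7-methoxyphthalid-4-yloxy}-4-methoxy-6-methylbenzoic acid
Conditions: H2 (1 atm), Pd/C (10% Pd on carbon), EtOAc, rt
Reagents that add atoms: none
Why: Hydrogenolysis of the benzyl ester and the aryl benzyl ether frees exactly the A6 acid and the B1 phenol; tert-butyl ester, silyl ether, lactone and diaryl ether are inert under neutral conditions.

Step 16
Reactants: 24 3-(tert-butoxycarbonyl)-2-{6-[(tert-butyldiphenylsilyloxy)methyl]-5-hydroxy-7-methoxyphthalid-4-yloxy}-4-methoxy-6-methylbenzoic acid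
Product: 25 protected depsidone (conneotricone A3,B3-dimethyl ether A4 tert-butyl ester B2 O-silyl ether)
Conditions: EDC·HCl, DMAP (0.3 equiv), CH2Cl2 (0.005 M), rt
Reagents that add atoms: none
Why: Steglich-type carbodiimide lactonisation; only the A6 acid is free and the diaryl ether holds the B1 phenol next to it, so the seven-membered aryl ester closes, while the A4 tert-butyl ester cannot transacylate.

Step 17
Reactants: 25 protected depsidone
Product: 26 conneotricone B2 O-(tert-butyldiphenylsilyl) ether
Conditions: BCl3 (1 M in CH2Cl2, 8 equiv), CH2Cl2, −78 → 0 °C; ice-water quench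
Reagents that add atoms: none
Why: BCl3 cleaves aryl methyl ethers ortho to a carbonyl through a six-membered boron chelate (A3–OMe beside the A4 ester, B3–OMe beside the phthalide carbonyl) and tert-butyl esters by ionisation; the diaryl ether, aryl ester and lactone are not chelated and should survive at or below 0 °C, and the hindered silyl ether oxygen is poorly coordinated.

Step 18
Reactants: 26 conneotricone B2 O-(tert-butyldiphenylsilyl) ether
Product: 27 conneotricone
Conditions: HF·pyridine, THF–pyridine, 0 °C → rt (polypropylene vessel)
Reagents that add atoms: none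
Why: Fluoride-driven Si–O cleavage under buffered, weakly acidic conditions frees the benzylic alcohol without base, so the depsidone ester and the phthalide are not opened.

## Compound list

1 | methyl orsellinate (methyl 2,4-dihydroxy-6-methylbenzoate) | COC(=O)c1c(C)cc(O)cc1O | starting material
2 | methyl 2,4-diacetoxy-6-methylbenzoate | COC(=O)c1c(C)cc(OC(C)=O)cc1OC(C)=O | intermediate
3 | methyl 2,4-diacetoxy-6-(bromomethyl)benzoate | COC(=O)c1c(CBr)cc(OC(C)=O)cc1OC(C)=O | intermediate (not isolated)
4 | 5,7-dihydroxyphthalide | O=C1OCc2cc(O)cc(O)c21 | intermediate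
5 | 4-bromo-5,7-dihydroxyphthalide | O=C1OCc2c(Br)c(O)cc(O)c21 | intermediate
6 | 4-bromo-6-formyl-5,7-dihydroxyphthalide | O=C1OCc2c(Br)c(O)c(C=O)c(O)c21 | intermediate
7 | 5-benzyloxy-4-bromo-6-formyl-7-hydroxyphthalide | O=C1OCc2c(Br)c(OCc3ccccc3)c(C=O)c(O)c21 | intermediate
8 | 5-benzyloxy-4-bromo-6-formyl-7-methoxyphthalide | O=C1OCc2c(Br)c(OCc3ccccc3)c(C=O)c(OC)c21 | intermediate
9 | 5-benzyloxy-4-bromo-6-(hydroxymethyl)-7-methoxyphthalide | O=C1OCc2c(Br)c(OCc3ccccc3)c(CO)c(OC)c21 | intermediate
10 | 5-benzyloxy-4-bromo-6-[(tert-butyldiphenylsilyloxy)methyl]-7-methoxyphthalide | O=C1OCc2c(Br)c(OCc3ccccc3)c(CO[Si](c3ccccc3)(c3ccccc3)C(C)(C)C)c(OC)c21 | intermediate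
11 | 5-benzyloxy-6-[(tert-butyldiphenylsilyloxy)methyl]-7-methoxy-4-(4,4,5,5-tetramethyl-1,3,2-dioxaborolan-2-yl)phthalide | O=C1OCc2c(B3OC(C)(C)C(C)(C)O3)c(OCc3ccccc3)c(CO[Si](c3ccccc3)(c3ccccc3)C(C)(C)C)c(OC)c21 | intermediate (not isolated)
12 | 5-benzyloxy-6-[(tert-butyldiphenylsilyloxy)methyl]-4-hydroxy-7-methoxyphthalide (ring B phenol) | O=C1OCc2c(O)c(OCc3ccccc3)c(CO[Si](c3ccccc3)(c3ccccc3)C(C)(C)C)c(OC)c21 | intermediate
13 | tert-butyl methyl malonate | COC(=O)CC(=O)OC(C)(C)C | starting material
14 | 1-tert-butyl 3-methyl 2-[bis(methylsulfanyl)methylidene]propanedioate | COC(=O)C(=C(SC)SC)C(=O)OC(C)(C)C | intermediate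
15 | benzyl acetoacetate (benzyl 3-oxobutanoate) | CC(=O)CC(=O)OCc1ccccc1 | starting material
16 | 1-tert-butyl 3-methyl 2-[2-(benzyloxycarbonyl)-1-(methylsulfanyl)-3-oxobutylidene]propanedioate (productive double-bond isomer drawn, methyl ester cis to the acetoacetate carbon; isomers interconvert) | COC(=O)/C(C(=O)OC(C)(C)C)=C(/SC)C(C(C)=O)C(=O)OCc1ccccc1 | intermediate (not isolated)
17 | 5-benzyl 3-tert-butyl 6-methyl-4-(methylsulfanyl)-2-oxo-2H-pyran-3,5-dicarboxylate | Cc1oc(=O)c(C(=O)OC(C)(C)C)c(SC)c1C(=O)OCc1ccccc1 | intermediate
18 | 5-benzyl 3-tert-butyl 4-(methanesulfonyl)-6-methyl-2-oxo-2H-pyran-3,5-dicarboxylate | Cc1oc(=O)c(C(=O)OC(C)(C)C)c(S(C)(=O)=O)c1C(=O)OCc1ccccc1 | intermediate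
19 | 5-benzyl 3-tert-butyl 4-{5-benzyloxy-6-[(tert-butyldiphenylsilyloxy)methyl]-7-methoxyphthalid-4-yloxy}-6-methyl-2-oxo-2H-pyran-3,5-dicarboxylate | Cc1oc(=O)c(C(=O)OC(C)(C)C)c(Oc2c(OCc3ccccc3)c(CO[Si](c3ccccc3)(c3ccccc3)C(C)(C)C)c(OC)c3c2COC3=O)c1C(=O)OCc1ccccc1 | intermediate
20 | 1,1-dimethoxyethene | C=C(OC)OC | starting material
21 | 5-benzyl 3-tert-butyl 4-(ArO)-8,8-dimethoxy-6-methyl-2-oxabicyclo[2.2.2]oct-4-en-3-one-type cycloadduct: lactone bridge O–C(=O) between the carbon bearing CH3 and the carbon bearing CO2tBu, CH2–C(OMe)2 bridge, alkene bridge bearing ArO and CO2Bn (racemic, one enantiomer drawn) | C[C@@]12OC(=O)[C@@](C(=O)OC(C)(C)C)(C(Oc3c(OCc4ccccc4)c(CO[Si](c4ccccc4)(c4ccccc4)C(C)(C)C)c(OC)c4c3COC4=O)=C1C(=O)OCc1ccccc1)C(OC)(OC)C2 | intermediate (not isolated)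
22 | 1-benzyl 3-tert-butyl 2-(ArO)-4,4-dimethoxy-6-methylcyclohexa-2,6-diene-1,3-dicarboxylate | CC1=C(C(=O)OCc2ccccc2)C(Oc2c(OCc3ccccc3)c(CO[Si](c3ccccc3)(c3ccccc3)C(C)(C)C)c(OC)c3c2COC3=O)=C(C(=O)OC(C)(C)C)C(OC)(OC)C1 | intermediate (not isolated)
23 | 1-benzyl 3-tert-butyl 2-{5-benzyloxy-6-[(tert-butyldiphenylsilyloxy)methyl]-7-methoxyphthalid-4-yloxy}-4-methoxy-6-methylbenzene-1,3-dicarboxylate | Cc1cc(OC)c(C(=O)OC(C)(C)C)c(Oc2c(OCc3ccccc3)c(CO[Si](c3ccccc3)(c3ccccc3)C(C)(C)C)c(OC)c3c2COC3=O)c1C(=O)OCc1ccccc1 | intermediate
24 | 3-(tert-butoxycarbonyl)-2-{6-[(tert-butyldiphenylsilyloxy)methyl]-5-hydroxy-7-methoxyphthalid-4-yloxy}-4-methoxy-6-methylbenzoic acid | Cc1cc(OC)c(C(=O)OC(C)(C)C)c(Oc2c(O)c(CO[Si](c3ccccc3)(c3ccccc3)C(C)(C)C)c(OC)c3c2COC3=O)c1C(=O)O | intermediate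
25 | protected depsidone: conneotricone with A3–OMe, A4–CO2tBu, B3–OMe and B2–CH2OSi(tBu)Ph2 | Cc1cc(OC)c(C(=O)OC(C)(C)C)c2c1C(=O)Oc1c(CO[Si](c3ccccc3)(c3ccccc3)C(C)(C)C)c(OC)c3c(c1O2)COC3=O | intermediate
26 | conneotricone B2 O-(tert-butyldiphenylsilyl) ether | Cc1cc(O)c(C(=O)O)c2c1C(=O)Oc1c(CO[Si](c3ccccc3)(c3ccccc3)C(C)(C)C)c(O)c3c(c1O2)COC3=O | intermediate
27 | conneotricone | Cc1cc(O)c(C(=O)O)c2c1C(=O)Oc1c(CO)c(O)c3c(c1O2)COC3=O | target

## Step count and risk

Total: 18 steps. Longest linear sequence: 15 steps (steps 1–9 and 13–18 from methyl orsellinate). The pyrone branch is 3 steps (10–12).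

**Step 14 (key step).** The cycloaddition may be too slow, because the 4-aryloxy group donates into the diene and the 6-methyl group crowds the terminus, so that thermal oligomerisation of the ketene acetal wins. Alternatively the ketene acetal may add at C4 and expel the aryloxide. The fallback changes the order of events so that the ring B fragment is not exposed. It sets out from pyrone 17 and runs the same cycloaddition with 20 to give 1-benzyl 3-tert-butyl 4-methoxy-6-methyl-2-(methylsulfanyl)benzene-1,3-dicarboxylate F1. Oxidation with mCPBA gives the sulfone 1-benzyl 3-tert-butyl 2-(methanesulfonyl)-4-methoxy-6-methylbenzene-1,3-dicarboxylate F2. The sulfonyl group, activated by two ortho esters, is then displaced by the cesium salt of phenol 12 (SNAr, DMF, 60–80 °C), which returns to the route at 23.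

**Step 13.** The hindered phenoxide may attack C6 or C2 of the pyrone and open the ring, or substitution at C4 may stall between the two esters. The fallback makes the C–O bond before the pyrone exists. From ketene dithioacetal 14 and phenol 12 (NaH, DMF, warm), one methylsulfanyl group is displaced to give the O,S-ketene acetal 1-tert-butyl 3-methyl 2-[(ArO)(methylsulfanyl)methylidene]propanedioate F3. Condensation of F3 with benzyl acetoacetate 15 under the conditions of step 11 expels the second methylsulfanyl group (the better leaving group of the two), closes the lactone and arrives at 19.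

**Step 11.** Vinylic substitution at the weakly electrophilic malonate-derived dithioacetal may be slow. The released methanethiolate may dealkylate the benzyl ester. Ring closure may go through carbon instead of oxygen and give a benzenoid by-product. The fallback exchanges the roles of the partners. From 15, CS2, K2CO3 and MeI give the α-oxoketene dithioacetal benzyl 2-[bis(methylsulfanyl)methylidene]-3-oxobutanoate F4. The potassium enolate of malonate 13 displaces one methylsulfanyl group; the adduct is a double-bond isomer of 16 and lactonises in the same way, coming back at 17.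

**Step 17.** BCl3 may attack the benzylic C–O bond at B2 (loss of the silyl group and ionisation to a benzylic chloride), or may leave the crowded A3 methyl ether partly intact at the temperature the rest of the molecule tolerates. The fallback removes the labile benzylic C–O bond before the Lewis acid is used.
- From 25, HF·pyridine gives the free alcohol, conneotricone A3,B3-dimethyl ether A4 tert-butyl ester F5.
- MnO2 in CH2Cl2 oxidises it to the B2 aldehyde F6.
- BCl3 as in step 17 then gives the aldehyde acid F7 (the B2 formyl analogue of 27). The formyl group is inert to BCl3 and adds a second chelation site for the B3 methyl ether.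
- A short chemoselective reduction of the aldehyde (NaBH4, THF–H2O, 0 °C, acidic quench) returns to the route at 27.

**Step 9.** Oxidative addition at the electron-rich, ortho-substituted bromide may be slow, with protodebromination in competition, and boronate may be lost before the oxidation. The fallback forms the C–O bond directly by palladium-catalysed hydroxylation of 10 (Pd2(dba)3, tBuBrettPhos, CsOH·H2O, 1,4-dioxane–H2O, 60 °C, then acidification to re-close any opened phthalide). It gives 12 without a boron intermediate and makes no compound outside the list (F0).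

## Further compounds

F1 | step 14 | 1-benzyl 3-tert-butyl 4-methoxy-6-methyl-2-(methylsulfanyl)benzene-1,3-dicarboxylate | Cc1cc(OC)c(C(=O)OC(C)(C)C)c(SC)c1C(=O)OCc1ccccc1
F2 | step 14 | 1-benzyl 3-tert-butyl 2-(methanesulfonyl)-4-methoxy-6-methylbenzene-1,3-dicarboxylate | Cc1cc(OC)c(C(=O)OC(C)(C)C)c(S(C)(=O)=O)c1C(=O)OCc1ccccc1
F3 | step 13 | 1-tert-butyl 3-methyl 2-[(ArO)(methylsulfanyl)methylidene]propanedioate (Ar = phthalid-4-yl group of 12; double-bond isomers interconvert, geometry not fixed) | COC(=O)C(C(=O)OC(C)(C)C)=C(SC)Oc1c(OCc2ccccc2)c(CO[Si](c2ccccc2)(c2ccccc2)C(C)(C)C)c(OC)c2c1COC2=O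
F4 | step 11 | benzyl 2-[bis(methylsulfanyl)methylidene]-3-oxobutanoate | CC(=O)C(=C(SC)SC)C(=O)OCc1ccccc1
F5 | step 17 | conneotricone A3,B3-dimethyl ether A4 tert-butyl ester (free B2 hydroxymethyl) | Cc1cc(OC)c(C(=O)OC(C)(C)C)c2c1C(=O)Oc1c(CO)c(OC)c3c(c1O2)COC3=O
F6 | step 17 | B2 formyl analogue of F5 | Cc1cc(OC)c(C(=O)OC(C)(C)C)c2c1C(=O)Oc1c(C=O)c(OC)c3c(c1O2)COC3=O
F7 | step 17 | B2 formyl analogue of conneotricone (free A3–OH, B3–OH and A4–CO2H) | Cc1cc(O)c(C(=O)O)c2c1C(=O)Oc1c(C=O)c(O)c3c(c1O2)COC3=O
F0 | step 9 | none | none
A1 | alternative 1 | hexasubstituted ring B benzoate (B3 silyl ether, B6 free phenol, B1 benzyl ether) | COC(=O)c1c(O[Si](C)(C)C(C)(C)C)c(COCOC)c(OCc2ccccc2)c(O)c1CO[Si](C)(C)C(C)(C)C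
A2 | alternative 1 | 4-benzyloxy-2-(tert-butyldimethylsilyloxy)-3-[(methoxymethoxy)methyl]furan | COCOCc1c(OCc2ccccc2)coc1O[Si](C)(C)C(C)(C)C
A3 | alternative 1 | methyl 4-(tert-butyldimethylsilyloxy)but-2-ynoate | COC(=O)C#CCO[Si](C)(C)C(C)(C)C
A4 | alternative 2 | conneotricone A3 methyl ether A4 methyl ester | Cc1cc(OC)c(C(=O)OC)c2c1C(=O)Oc1c(CO)c(O)c3c(c1O2)COC3=O
A5 | alternative 2 | depsidone with B4 bromide and B5 hydroxymethyl in place of the phthalide (A3 methyl ether, A4 methyl ester) | Cc1cc(OC)c(C(=O)OC)c2c1C(=O)Oc1c(CO)c(O)c(Br)c(CO)c1O2
A6 | alternative 3 | depsidone with A3 triflate, A4 methyl ester, B2 acetoxymethyl, B3 methyl ether | Cc1cc(OS(=O)(=O)C(F)(F)F)c(C(=O)OC)c2c1C(=O)Oc1c(COC(C)=O)c(OC)c3c(c1O2)COC3=O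
A7 | alternative 3 | xanthone precursor of A6 (ketone bridging A6 and B1) | Cc1cc(OS(=O)(=O)C(F)(F)F)c(C(=O)OC)c2c1C(=O)c1c(COC(C)=O)c(OC)c3c(c1O2)COC3=O
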